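**Plan**

1. The target is achiral. Its pentacyclic core runs ring B – 1,4-dioxin – ring C – furan – ring D and carries two identical 3,5-dihydroxyphenyl ethers. Ring A sits on the oxygen at B1, between B2–OH and the dioxin oxygen on B6. Ring E sits on the oxygen at D2, between D3–OH and the furan oxygen on D1.
2. Enabling feature: rings A and E each bear oxygen on three alternating carbons and are isomers (C6H5O2) of a 6-methyl-2-oxo-2H-pyran-4-yl group. The first cut is therefore one ring C–C bond in A and one in E (resorcinol C1–C2, which is pyrone lactone carbon to pyrone methyl carbon). This turns both crowded diaryl ethers into vinylogous esters at an unhindered pyrone carbon.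
3. Further cuts, in order: the two pyranyl C–O bonds, dioxin bond B5–O–C6 (Ullmann), dioxin bond C1–O–B6 (SNAr), furan bond C5–D6 (direct arylation), furan bond C4–O–D1 (SNAr).
4. Forward: ring C (from O-benzylvanillin) is joined to ring D and the furan is closed. Ring B is added as a mirror-symmetric 2-fluoroisophthalaldehyde and the dioxin is closed. Both pyranyl ethers are made, rings A and E are formed together, and the five methyl ethers fall last.
5. The oxygens on C4, B1, B5 and D2 all start as formyl groups, which on rings B and D first activate fluoride displacement and are then exchanged for OH by Baeyer–Villiger oxidation. Cyclisation of the symmetric ring B resorcinol fixes the dioxin regiochemistry and leaves B1–OH free without a protecting group.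
6. Stereochemistry: there is no stereocentre and no hindered axis to set. Only the cis relation across the former pyrone double bond matters, and it is inherited from the ring.

Key step: step 15

Labels:
- Ring B: B1 (O–ring A), B2 (OH), B3 (H), B4 (OH), B5 (dioxin O to C6), B6 (dioxin O to C1).
- Ring C: C1 (dioxin O), C2 (OH), C3 (H), C4 (furan O), C5 (bonded to D6), C6 (dioxin O).
- Ring D: D1 (furan O), D2 (O–ring E), D3 (OH), D4 (H), D5 (OH), D6 (bonded to C5).
- Pyrone atoms: O1 (ring oxygen), P2 (lactone carbonyl carbon), P3, P4 (aryloxy carbon), P5, P6, P7 (methyl carbon).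
- Dibenzofuran intermediates are numbered with the formyl group at position 4.

Assumption: rotation about the C1–O–B6 ether bonds is fast at the reaction temperatures, so the two formyl groups (later hydroxyl groups) on ring B are chemically equivalent.

**Step 1**
Reactants: 1 4-(benzyloxy)-3-methoxybenzaldehyde
Product: 2 4-(benzyloxy)-2-bromo-5-methoxybenzaldehyde
Conditions: Br2, NaOAc, AcOH, rt
Reagents that add atoms: bromine, BrBr
Why: Electrophilic aromatic bromination attacks the position para to the methoxy group and ortho to the formyl group (future C5), the established site in 4-O-alkylvanillins, while acetate buffers the HBr so that the benzyl ether survives.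

**Step 2**
Reactants: 2 4-(benzyloxy)-2-bromo-5-methoxybenzaldehyde
Product: 4 4-(benzyloxy)-2-bromo-5-methoxyphenol, via aryl formate 3 (not isolated)
Conditions: mCPBA, CH2Cl2, rt; then K2CO3 (cat.), MeOH, rt
Reagents that add atoms: mCPBA, OOC(=O)c1cccc(Cl)c1
Why: Baeyer–Villiger oxidation of an electron-rich benzaldehyde (aryl migration favoured by the para benzyloxy group) followed by methanolysis of the formate installs the C4 phenol without touching the bromide or the benzyl ether.

**Step 3**
Reactants: 5 1-fluoro-3,5-dimethoxybenzene
Product: 7 2-fluoro-4,6-dimethoxybenzaldehyde, via iminium chloride 6 (not isolated)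
Conditions: POCl3, DMF, 0 → 70 °C; then ice-water
Reagents that add atoms: DMF, CN(C)C=O; water, O
Why: Vilsmeier–Haack formylation goes para to one methoxy group and next to the small fluorine rather than between the two methoxy groups, which gives a fluoride activated by an ortho formyl group that is also the latent D2 oxygen.

**Step 4**
Reactants: 4 4-(benzyloxy)-2-bromo-5-methoxyphenol; 7 2-fluoro-4,6-dimethoxybenzaldehyde
Product: 8 2-[4-(benzyloxy)-2-bromo-5-methoxyphenoxy]-4,6-dimethoxybenzaldehyde
Conditions: K2CO3, DMA, 120 °C
Reagents that add atoms: none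
Why: In this nucleophilic aromatic substitution (addition–elimination) the phenoxide of 4 displaces the fluoride ortho to the formyl group, both methoxy groups lie meta to the reacting carbon and so do not oppose the Meisenheimer charge, and the aryl bromide is inert without a metal catalyst.

**Step 5**
Reactants: 8 2-[4-(benzyloxy)-2-bromo-5-methoxyphenoxy]-4,6-dimethoxybenzaldehyde
Product: 9 8-(benzyloxy)-1,3,7-trimethoxydibenzo[b,d]furan-4-carbaldehyde
Conditions: Pd(OAc)2 (5 mol %), PCy3·HBF4 (10 mol %), PivOH (30 mol %), K2CO3, DMA, 110 °C
Reagents that add atoms: none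
Why: In this intramolecular direct arylation by concerted metalation–deprotonation, zerovalent palladium inserts into the only C–Br bond (C5) and the pivalate-assisted C–H cleavage can occur only at D6, the sole free position ortho to the ether oxygen on ring D, so the furan closes with one regiochemical outcome.

**Step 6**
Reactants: 9 8-(benzyloxy)-1,3,7-trimethoxydibenzo[b,d]furan-4-carbaldehyde
Product: 10 8-hydroxy-1,3,7-trimethoxydibenzo[b,d]furan-4-carbaldehyde
Conditions: H2 (1 atm), Pd/C (10 wt % Pd), EtOAc–THF, rt
Reagents that add atoms: none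
Why: Catalytic hydrogenolysis removes the benzyl aryl ether when no halogen is left in the molecule, and the formyl group, a vinylogous carbonate flanked by two oxygen-bearing carbons, is slow to reduce under one atmosphere of hydrogen.

**Step 7**
Reactants: 10 8-hydroxy-1,3,7-trimethoxydibenzo[b,d]furan-4-carbaldehyde
Product: 11 9-bromo-8-hydroxy-1,3,7-trimethoxydibenzo[b,d]furan-4-carbaldehyde
Conditions: Br2 (1.0 equiv), t-BuNH2 (2 equiv), toluene–CH2Cl2, −30 → −78 °C
Reagents that add atoms: bromine, BrBr
Why: In this amine-mediated ortho-bromination of a phenol, preformed N-bromo-tert-butylamine is too weak an electrophile for aryl ethers and delivers bromine through the hydrogen-bonded phenol–amine pair to C6, the only free position ortho or para to the C1 hydroxyl.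

**Step 8**
Reactants: 5 1-fluoro-3,5-dimethoxybenzene
Product: 12 2,4-dibromo-3-fluoro-1,5-dimethoxybenzene
Conditions: NBS (2.05 equiv), MeCN, 0 °C → rt
Reagents that add atoms: N-bromosuccinimide, O=C1CCC(=O)N1Br
Why: Twofold electrophilic aromatic bromination with NBS in acetonitrile is para-selective with respect to methoxy groups, so both positions flanking fluorine react and the position between the methoxy groups (future B3) stays free.

**Step 9**
Reactants: 12 2,4-dibromo-3-fluoro-1,5-dimethoxybenzene
Product: 15 2-fluoro-4,6-dimethoxybenzene-1,3-dicarbaldehyde, via lithium hemiaminal 13 (not isolated), via dilithium bis-hemiaminal 14 (not isolated)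
Conditions: n-BuLi (1.05 equiv), THF, −78 °C; DMF (1.05 equiv); n-BuLi (1.2 equiv), −78 °C; DMF (3 equiv); then 1 M HCl
Reagents that add atoms: DMF, CN(C)C=O
Why: Two rounds of bromine–lithium exchange and Bouveault formylation run in one flask, because the first tetrahedral DMF adduct masks the new aldehyde during the second exchange and −78 °C keeps the ortho-fluoro aryllithiums from losing LiF.

**Step 10**
Reactants: 11 9-bromo-8-hydroxy-1,3,7-trimethoxydibenzo[b,d]furan-4-carbaldehyde; 15 2-fluoro-4,6-dimethoxybenzene-1,3-dicarbaldehyde
Product: 16 2-[(9-bromo-4-formyl-1,3,7-trimethoxydibenzo[b,d]furan-8-yl)oxy]-4,6-dimethoxybenzene-1,3-dicarbaldehyde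
Conditions: K2CO3, DMF, 80 °C
Reagents that add atoms: none
Why: Nucleophilic aromatic substitution occurs on a fluoride activated by two ortho formyl groups, which compensates for the two ortho substituents (OMe, Br) of the phenoxide, and the mirror plane of 15 through its C–F bond removes any regiochemical question.

**Step 11**
Reactants: 16 2-[(9-bromo-4-formyl-1,3,7-trimethoxydibenzo[b,d]furan-8-yl)oxy]-4,6-dimethoxybenzene-1,3-dicarbaldehyde
Product: 18 2-[(9-bromo-4-hydroxy-1,3,7-trimethoxydibenzo[b,d]furan-8-yl)oxy]-4,6-dimethoxybenzene-1,3-diol, via triformate 17 (not isolated)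
Conditions: mCPBA (4 equiv), CH2Cl2, 0 °C → rt; then K2CO3 (cat.), MeOH, 0 °C, Ar
Reagents that add atoms: mCPBA, OOC(=O)c1cccc(Cl)c1
Why: Threefold Baeyer–Villiger oxidation of 2,4,6-trioxygenated benzaldehydes (the best aryl migrators) and formate methanolysis unmask the B1, B5 and D2 phenols in one operation, the aryl bromide being inert to peracid.

**Step 12**
Reactants: 18 2-[(9-bromo-4-hydroxy-1,3,7-trimethoxydibenzo[b,d]furan-8-yl)oxy]-4,6-dimethoxybenzene-1,3-diol
Product: 19 core bisphenol (OH on B1 and D2; OMe on B2, B4, C2, D3, D5)
Conditions: CuI (20 mol %), N,N-dimethylglycine (40 mol %), Cs2CO3, 1,4-dioxane, 100 °C, Ar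
Reagents that add atoms: none
Why: In this intramolecular Ullmann-type O-arylation with monovalent copper, either of the two equivalent ring B phenoxides reaches C6–Br through a six-membered transition state and closes the 1,4-dioxin, which leaves the other as the B1 phenol next to B6, while the D2 phenoxide has no halide within reach and the electron-rich ring C allows no Smiles rearrangement.

**Step 13**
Reactants: 20 4-hydroxy-6-methyl-2H-pyran-2-one
Product: 21 4-bromo-6-methyl-2H-pyran-2-one
Conditions: PBr3, DMF, 0 → 60 °C
Reagents that add atoms: phosphorus tribromide, BrP(Br)Br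
Why: Vilsmeier-type bromodehydroxylation of a vinylogous acid is the standard preparation of this 4-bromopyrone.

**Step 14**
Reactants: 19 core bisphenol; 21 4-bromo-6-methyl-2H-pyran-2-one
Product: 22 core pentamethyl ether bis(6-methyl-2-oxo-2H-pyran-4-yl) ether (pyranyl groups on O–B1 and O–D2)
Conditions: 21 (2.5 equiv), Cs2CO3, MeCN, 40 °C
Reagents that add atoms: none
Why: Addition–elimination at the vinylogous acyl bromide is the known reaction of 4-halo-2-pyrones with O-, N- and S-nucleophiles, and because P4 is flanked only by two CH groups the two ortho substituents on each phenoxide cost far less than in an arylation.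

**Step 15**
Reactants: 22 core pentamethyl ether bis(6-methyl-2-oxo-2H-pyran-4-yl) ether
Product: 24 core pentamethyl ether bearing free rings A and E (two 3,5-dihydroxyphenyl ethers), via bis(ketene enolate) 23 (not isolated)
Conditions: KN(SiMe3)2 (5 equiv), toluene–THF, 0.005 M, −78 → 100 °C; then 1 M HCl
Reagents that add atoms: none
Why: Proposed new method: KN(SiMe3)2 deprotonates the methyl carbon P7 of each pyrone (the site at which amide bases are known to metalate 4-alkoxy-6-methyl-2-pyrones), and on heating each trienolate expels its own ring oxygen O1 from the lactone carbon P2 in an E1cB step, which opens the lactone to a dienylketene that ends in the methyl ketone enolate and keeps P3 and P6 cis across P4=P5. After rotation about P5–P6 the enolate carbon P7 adds to the ketene carbon P2, a Claisen-type C-acylation (6-(enolexo)-exo-dig by the ring-closure rules, or equally a 6π electrocyclisation) that makes the one new C–C bond of ring A and, independently, of ring E, and tautomerisation of each cyclohexadienone to the 5-aryloxyresorcinolate renders it irreversible, whereas reclosure through oxygen merely returns the pyrone anion. The closest known reaction types are the alkoxide-induced recyclisation of triacetic acid lactone and its 4-methyl ether to phloroglucinol derivatives, the base-induced rearrangement of enol δ-lactones and 5-oxohexanoates to cyclohexane-1,3-diones, ketene formation from aryl ester enolates and the closure of dienylketenes to phenols. The selectivity required is cleavage of the lactone C–O bond without loss of the core phenoxide from P4 by addition–elimination, which is why the classical alkoxide-in-alcohol medium is replaced by a bulky amide in a hydrocarbon–ether solvent: no small nucleophile is present, both faces of P4 are screened by the two ortho substituents of the perpendicular ring B or ring D, and neither the ring anion nor the open chain offers a β-elimination path for the aryloxy group. High dilution holds back attack of one pyrone anion on another pyrone, and more than two equivalents of base per pyrone prevent the acidic product from quenching unreacted anion. No stereocentre is formed.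

**Step 16**
Reactants: 24 core pentamethyl ether bearing free rings A and E
Product: 25 phlorofucofuroeckol A
Conditions: BBr3 (15 equiv), CH2Cl2, −78 °C → rt; then H2O
Reagents that add atoms: none
Why: Lewis-acid cleavage of aryl methyl ethers with BBr3 removes the five methyl groups, whereas the diaryl ether, dioxin and furan C–O bonds offer bromide no sp3 carbon to attack and remain.

**Compound list**

1 | 4-(benzyloxy)-3-methoxybenzaldehyde (O-benzylvanillin) | COc1cc(C=O)ccc1OCc1ccccc1 | starting material
2 | 4-(benzyloxy)-2-bromo-5-methoxybenzaldehyde | COc1cc(C=O)c(Br)cc1OCc1ccccc1 | intermediate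
3 | 4-(benzyloxy)-2-bromo-5-methoxyphenyl formate | COc1cc(OC=O)c(Br)cc1OCc1ccccc1 | intermediate
4 | 4-(benzyloxy)-2-bromo-5-methoxyphenol | COc1cc(O)c(Br)cc1OCc1ccccc1 | intermediate
5 | 1-fluoro-3,5-dimethoxybenzene | COc1cc(F)cc(OC)c1 | starting material
6 | N-[(2-fluoro-4,6-dimethoxyphenyl)methylidene]-N-methylmethanaminium chloride | COc1cc(F)c(C=[N+](C)C)c(OC)c1.[Cl-] | intermediate
7 | 2-fluoro-4,6-dimethoxybenzaldehyde | COc1cc(F)c(C=O)c(OC)c1 | intermediate
8 | 2-[4-(benzyloxy)-2-bromo-5-methoxyphenoxy]-4,6-dimethoxybenzaldehyde | COc1cc(OC)c(C=O)c(Oc2cc(OC)c(OCc3ccccc3)cc2Br)c1 | intermediate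
9 | 8-(benzyloxy)-1,3,7-trimethoxydibenzo[b,d]furan-4-carbaldehyde | COc1cc(OC)c2c(c1C=O)oc1cc(OC)c(OCc3ccccc3)cc12 | intermediate
10 | 8-hydroxy-1,3,7-trimethoxydibenzo[b,d]furan-4-carbaldehyde | COc1cc(OC)c2c(c1C=O)oc1cc(OC)c(O)cc12 | intermediate
11 | 9-bromo-8-hydroxy-1,3,7-trimethoxydibenzo[b,d]furan-4-carbaldehyde | COc1cc(OC)c2c(c1C=O)oc1cc(OC)c(O)c(Br)c12 | intermediate
12 | 2,4-dibromo-3-fluoro-1,5-dimethoxybenzene | COc1cc(OC)c(Br)c(F)c1Br | intermediate
13 | lithium (3-bromo-2-fluoro-4,6-dimethoxyphenyl)(dimethylamino)methanolate (configuration not controlled, lost on work-up) | COc1cc(OC)c(C([O-])N(C)C)c(F)c1Br.[Li+] | intermediate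
14 | dilithium (2-fluoro-4,6-dimethoxy-1,3-phenylene)bis[(dimethylamino)methanolate] (configuration not controlled, lost on work-up) | COc1cc(OC)c(C([O-])N(C)C)c(F)c1C([O-])N(C)C.[Li+].[Li+] | intermediate
15 | 2-fluoro-4,6-dimethoxybenzene-1,3-dicarbaldehyde | COc1cc(OC)c(C=O)c(F)c1C=O | intermediate
16 | 2-[(9-bromo-4-formyl-1,3,7-trimethoxydibenzo[b,d]furan-8-yl)oxy]-4,6-dimethoxybenzene-1,3-dicarbaldehyde | COc1cc(OC)c2c(c1C=O)oc1cc(OC)c(Oc3c(C=O)c(OC)cc(OC)c3C=O)c(Br)c12 | intermediate
17 | triformate of 18 (formates on B1, B5 and D2) | COc1cc(OC)c2c(c1OC=O)oc1cc(OC)c(Oc3c(OC=O)c(OC)cc(OC)c3OC=O)c(Br)c12 | intermediate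
18 | 2-[(9-bromo-4-hydroxy-1,3,7-trimethoxydibenzo[b,d]furan-8-yl)oxy]-4,6-dimethoxybenzene-1,3-diol | COc1cc(OC)c2c(c1O)oc1cc(OC)c(Oc3c(O)c(OC)cc(OC)c3O)c(Br)c12 | intermediate
19 | core bisphenol: benzofuran-fused dibenzo[1,4]dioxin with OH on B1 and D2 and OMe on B2, B4, C2, D3, D5 | COc1cc(OC)c2c(c1O)Oc1c(OC)cc3oc4c(O)c(OC)cc(OC)c4c3c1O2 | intermediate
20 | 4-hydroxy-6-methyl-2H-pyran-2-one (triacetic acid lactone) | CC1=CC(O)=CC(=O)O1 | starting material
21 | 4-bromo-6-methyl-2H-pyran-2-one | CC1=CC(Br)=CC(=O)O1 | intermediate
22 | core pentamethyl ether bis(6-methyl-2-oxo-2H-pyran-4-yl) ether | CC1=CC(Oc2c(OC)cc(OC)c3c2Oc2c(OC)cc4oc5c(OC6=CC(=O)OC(C)=C6)c(OC)cc(OC)c5c4c2O3)=CC(=O)O1 | intermediate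
23 | dipotassium salt in which each pyranyl group is opened to a 4-(aryloxy)-6-oxohexa-1,3,5-trien-2-olate, P3 and P6 cis across P4=P5 | [K+].[K+].C=C([O-])\C=C(/C=C=O)Oc1c(OC)cc(OC)c2c1Oc1c(OC)cc3oc4c(OC(/C=C=O)=C/C(=C)[O-])c(OC)cc(OC)c4c3c1O2 | intermediate
24 | core pentamethyl ether of the target with rings A and E free | Oc1cc(O)cc(Oc2c(OC)cc(OC)c3c2Oc2c(OC)cc4oc5c(Oc6cc(O)cc(O)c6)c(OC)cc(OC)c5c4c2O3)c1 | intermediate
25 | phlorofucofuroeckol A | Oc1cc(O)cc(Oc2c(O)cc(O)c3c2Oc2c(O)cc4oc5c(Oc6cc(O)cc(O)c6)c(O)cc(O)c5c4c2O3)c1 | target

**Counts**

Total steps: 16. Longest linear sequence: 12 (steps 1, 2, 4, 5, 6, 7, 10, 11, 12, 14, 15, 16).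

**Steps most likely to fail**

(a) Step 15. The pyrone anions may fail to open below the temperature at which they attack one another. The core phenoxide may also be lost from P4 by addition–elimination with product phenoxides. The fallback uses known Ullmann ether chemistry. It sets out from 19 and comes back at 25. Double O-arylation of 19 with 1-iodo-3,5-dimethoxybenzene (CuI, picolinic acid, K3PO4, DMSO, 100 °C, a system suited to ortho-substituted phenols) should give the nonamethyl ether of the target F1. Exhaustive demethylation of it with BBr3 in CH2Cl2 should deliver 25.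

(b) Step 7. Site selectivity may be poor, with bromination at D4 of the trialkoxy ring competing with attack at C6 next to the phenol. The fallback carries the C6 bromine in from the start and closes the furan through a more reactive C–I bond. It sets out from 7 and comes back at 11.
- Commercial 5-bromovanillin is capped with MOMCl and i-Pr2NEt to give 3-bromo-5-methoxy-4-(methoxymethoxy)benzaldehyde F2.
- Baeyer–Villiger oxidation with mCPBA gives the aryl formate F3, and methanolysis gives 3-bromo-5-methoxy-4-(methoxymethoxy)phenol F4.
- NIS iodinates ortho to the hydroxyl and para to the methoxy group, the same preference that leads from 5-bromovanillin to 5,6-dibromovanillin, and gives 3-bromo-2-iodo-5-methoxy-4-(methoxymethoxy)phenol F5.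
- Fluoride displacement on 7 (K2CO3, DMA) gives the diaryl ether F6.
- Direct arylation with Pd(OAc)2, PPh3 and K2CO3 at 90 °C engages only the C–I bond and gives the bromodibenzofuran MOM ether F7.
- HCl in MeOH removes the acetal and delivers 11.

(c) Step 9. The ortho-fluoro aryllithium may lose LiF (aryne formation), or the second bromine–lithium exchange may stay incomplete. The fallback replaces organometallic formylation by electrophilic formylation. It sets out from 7 and comes back at 15. Rieche formylation of 7 (Cl2CHOMe, TiCl4, CH2Cl2, 0 °C → rt) should enter the position between fluorine and the 4-methoxy group, para to the 6-methoxy group, and makes no new compound on the way.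

**Further compounds**

F1 | step 15 | nonamethyl ether of phlorofucofuroeckol A | COc1cc(OC)cc(Oc2c(OC)cc(OC)c3c2Oc2c(OC)cc4oc5c(Oc6cc(OC)cc(OC)c6)c(OC)cc(OC)c5c4c2O3)c1
F2 | step 7 | 3-bromo-5-methoxy-4-(methoxymethoxy)benzaldehyde | COCOc1c(Br)cc(C=O)cc1OC
F3 | step 7 | 3-bromo-5-methoxy-4-(methoxymethoxy)phenyl formate | COCOc1c(Br)cc(OC=O)cc1OC
F4 | step 7 | 3-bromo-5-methoxy-4-(methoxymethoxy)phenol | COCOc1c(Br)cc(O)cc1OC
F5 | step 7 | 3-bromo-2-iodo-5-methoxy-4-(methoxymethoxy)phenol | COCOc1c(Br)c(I)c(O)cc1OC
F6 | step 7 | 2-[3-bromo-2-iodo-5-methoxy-4-(methoxymethoxy)phenoxy]-4,6-dimethoxybenzaldehyde | COCOc1c(Br)c(I)c(Oc2cc(OC)cc(OC)c2C=O)cc1OC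
F7 | step 7 | 9-bromo-1,3,7-trimethoxy-8-(methoxymethoxy)dibenzo[b,d]furan-4-carbaldehyde | COCOc1c(OC)cc2oc3c(C=O)c(OC)cc(OC)c3c2c1Br
F0 | step 9 | none | none
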